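**Strategy.** Ring A (C1–C10, ten-membered) is closed at C1–C10 by an intramolecular Nozaki–Hiyama–Kishi addition of a C10 (Z)-vinyl iodide to the C1 aldehyde. The step exploits the array C1(=O)–C10H(CH3)–C9H2–C8H–O of ring A, a masked (Z)-4-hydroxy-2-enone: after oxidation the C8 hydroxyl bridges to C1, the rigid 1,8-hemiketal relays C8 to C10 on hydrogenation, and Mitsunobu esterification inverts C8. The precursor is an open-chain butenolide, built from Sharpless-epoxidised nerol by two aldol additions, that already carries the epoxide, the C13 acetate, an (8S) silyl ether and both reacting termini. Stereocentres: C4/C5 and C8 by catalysis, C6 and C10 by relay.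

Key step: step 14

Remark on the chemistry: germacrane numbering is used (C1 ketone carbon, C10 the CH(CH3) carbon, C11/C12/C13 lactone α-carbon, lactone carbonyl and CH2OAc carbon); the target is read as (4S,5R,6R,8R,10S) with a cis-4,5-epoxide (C3 and C6 on the same side).

Step 1
Reactants: 1 nerol, (2Z)-3,7-dimethylocta-2,6-dien-1-ol
Product: 2 [(2R,3S)-3-methyl-3-(4-methylpent-3-en-1-yl)oxiran-2-yl]methanol
Conditions: Ti(OiPr)4 (10 mol%), D-(−)-diethyl tartrate (12 mol%), t-BuOOH, 4 Å molecular sieves, CH2Cl2, −20 °C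
Reagents that add atoms: tert-butyl hydroperoxide, CC(C)(C)OO
Why: Sharpless asymmetric epoxidation; the titanium–D-tartrate complex should deliver oxygen to one face of the allylic (Z)-alkene and set C4 (S) and C5 (R) as the cis-epoxide, while the remote alkene, lacking a directing hydroxyl, should not react.

Step 2
Reactants: 2 [(2R,3S)-3-methyl-3-(4-methylpent-3-en-1-yl)oxiran-2-yl]methanol
Product: 3 (2S,3S)-3-methyl-3-(4-methylpent-3-en-1-yl)oxirane-2-carbaldehyde
Conditions: Dess–Martin periodinane, pyridine, CH2Cl2, 0 °C to rt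
Reagents that add atoms: none
Why: Dess–Martin oxidation of the primary alcohol under buffered conditions should spare the epoxide and its configuration (the C5 descriptor changes by priority only).

Step 3
Reactants: 3 (2S,3S)-3-methyl-3-(4-methylpent-3-en-1-yl)oxirane-2-carbaldehyde; 4 pent-3-yn-2-one
Product: 5 (6R)-6-hydroxy-6-[(2R,3S)-3-methyl-3-(4-methylpent-3-en-1-yl)oxiran-2-yl]hex-2-yn-4-one
Conditions: 4, LiN(SiMe3)2, THF, −78 °C; then 3, −78 °C; AcOH quench at −78 °C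
Reagents that add atoms: none
Why: Aldol addition of the kinetic lithium enolate of the methyl ketone; Felkin–Anh attack anti to the epoxide C–O bond should give the erythro epoxy alcohol, that is C6 (R).

Step 4
Reactants: 5 (6R)-6-hydroxy-6-[(2R,3S)-3-methyl-3-(4-methylpent-3-en-1-yl)oxiran-2-yl]hex-2-yn-4-one
Product: 6 (6R)-6-[(2R,3S)-3-methyl-3-(4-methylpent-3-en-1-yl)oxiran-2-yl]-6-(triethylsilyloxy)hex-2-yn-4-one
Conditions: Et3SiCl, imidazole, CH2Cl2, 0 °C
Reagents that add atoms: chlorotriethylsilane, CC[Si](Cl)(CC)CC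
Why: Silylation of the secondary alcohol blocks retro-aldol and oxa-Michael closure onto the ynone and allows clean enolisation at C7 in step 6.

Step 5
Reactants: 7 ethyl 3-bromo-2-oxopropanoate
Product: 8 ethyl 3-acetoxy-2-oxopropanoate
Conditions: KOAc, acetone, rt
Reagents that add atoms: potassium acetate, CC(=O)[O-].[K+]
Why: SN2 displacement of the activated α-bromo ketone by acetate gives the C11–C12–C13 unit with the C13 acetate in place.

Step 6
Reactants: 6 (6R)-6-[(2R,3S)-3-methyl-3-(4-methylpent-3-en-1-yl)oxiran-2-yl]-6-(triethylsilyloxy)hex-2-yn-4-one; 8 ethyl 3-acetoxy-2-oxopropanoate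
Product: 9 ethyl (4R)-2-(acetoxymethyl)-3-(but-2-ynoyl)-2-hydroxy-4-[(2R,3S)-3-methyl-3-(4-methylpent-3-en-1-yl)oxiran-2-yl]-4-(triethylsilyloxy)butanoate (diastereomers at C7 and C11)
Conditions: 6, LiN(SiMe3)2, THF, −78 °C; then 8; AcOH quench at −78 °C
Reagents that add atoms: none
Why: Crossed aldol addition of the only possible enolate (C7) to the ketone carbonyl of the keto ester, its most electrophilic site, forms C7–C11; the two new centres are left open because both become sp2 in step 8.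

Step 7
Reactants: 9 ethyl (4R)-2-(acetoxymethyl)-3-(but-2-ynoyl)-2-hydroxy-4-[(2R,3S)-3-methyl-3-(4-methylpent-3-en-1-yl)oxiran-2-yl]-4-(triethylsilyloxy)butanoate
Product: 11 [(5R)-4-(but-2-ynoyl)-3-hydroxy-5-[(2R,3S)-3-methyl-3-(4-methylpent-3-en-1-yl)oxiran-2-yl]-2-oxooxolan-3-yl]methyl acetate, via desilylated hydroxy ester 10 (not isolated)
Conditions: HF·pyridine, excess pyridine, THF, 0 °C to rt
Reagents that add atoms: none
Why: Fluoride desilylation frees the C6 hydroxyl, which should close the five-membered lactone on the ethyl ester (5-exo-trig lactonisation, favoured by the quaternary C11) without touching C6.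

Step 8
Reactants: 11 [(5R)-4-(but-2-ynoyl)-3-hydroxy-5-[(2R,3S)-3-methyl-3-(4-methylpent-3-en-1-yl)oxiran-2-yl]-2-oxooxolan-3-yl]methyl acetate
Product: 13 [(5R)-4-(but-2-ynoyl)-5-[(2R,3S)-3-methyl-3-(4-methylpent-3-en-1-yl)oxiran-2-yl]-2-oxo-2,5-dihydrofuran-3-yl]methyl acetate, via tertiary mesylate 12 (not isolated)
Conditions: MsCl, Et3N, CH2Cl2, −20 to 0 °C
Reagents that add atoms: none
Why: Aldol dehydration by mesylation of the C11 hydroxyl and E1cB loss through the acidic C7–H (α to the ynone) should give the tetrasubstituted butenolide C7=C11 under a base too weak to remove the C6–H.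

Step 9
Reactants: 13 [(5R)-4-(but-2-ynoyl)-5-[(2R,3S)-3-methyl-3-(4-methylpent-3-en-1-yl)oxiran-2-yl]-2-oxo-2,5-dihydrofuran-3-yl]methyl acetate
Product: 14 [(5R)-4-[(1S)-1-hydroxybut-2-yn-1-yl]-5-[(2R,3S)-3-methyl-3-(4-methylpent-3-en-1-yl)oxiran-2-yl]-2-oxo-2,5-dihydrofuran-3-yl]methyl acetate
Conditions: (R)-2-methyl-CBS-oxazaborolidine (0.5 equiv), catecholborane, toluene, −78 °C
Reagents that add atoms: none
Why: Corey–Bakshi–Shibata reduction; with the butenolide carbon as the large and the propynyl as the small group the (R)-catalyst should give the (S)-carbinol, the C8 epimer that the hemiketal relay and the final inversion require, and catecholborane at −78 °C should spare alkene, lactone and epoxide.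

Step 10
Reactants: 14 [(5R)-4-[(1S)-1-hydroxybut-2-yn-1-yl]-5-[(2R,3S)-3-methyl-3-(4-methylpent-3-en-1-yl)oxiran-2-yl]-2-oxo-2,5-dihydrofuran-3-yl]methyl acetate
Product: 16 [(5R)-4-[(1S)-1-hydroxybut-2-yn-1-yl]-5-[(2R,3S)-3-methyl-3-(3-oxopropyl)oxiran-2-yl]-2-oxo-2,5-dihydrofuran-3-yl]methyl acetate, via vicinal diol 15 (not isolated)
Conditions: OsO4 (2 mol%), NaIO4, 2,6-lutidine, dioxane/H2O 3:1, rt
Reagents that add atoms: osmium tetroxide (catalytic oxygen carrier), O=[Os](=O)(=O)=O; sodium periodate (terminal oxidant), [Na+].[O-]I(=O)(=O)=O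
Why: Lemieux–Johnson cleavage; only the electron-rich trisubstituted alkene should be dihydroxylated (the butenolide alkene is electron-poor, the alkyne inert), which unmasks the C1 aldehyde.

Step 11
Reactants: 16 [(5R)-4-[(1S)-1-hydroxybut-2-yn-1-yl]-5-[(2R,3S)-3-methyl-3-(3-oxopropyl)oxiran-2-yl]-2-oxo-2,5-dihydrofuran-3-yl]methyl acetate
Product: 17 [(5R)-4-[(1S,2Z)-1-hydroxy-3-(triethylsilyl)but-2-en-1-yl]-5-[(2R,3S)-3-methyl-3-(3-oxopropyl)oxiran-2-yl]-2-oxo-2,5-dihydrofuran-3-yl]methyl acetate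
Conditions: [Cp*Ru(MeCN)3]PF6 (3 mol%), Et3SiH, CH2Cl2, 0 °C to rt
Reagents that add atoms: triethylsilane, CC[SiH](CC)CC
Why: Ruthenium-catalysed trans-hydrosilylation of a propargylic alcohol; the hydroxyl should direct silicon to the distal alkyne carbon C10 and the trans addition places silicon cis to C8, giving the (Z)-vinylsilane.

Step 12
Reactants: 17 [(5R)-4-[(1S,2Z)-1-hydroxy-3-(triethylsilyl)but-2-en-1-yl]-5-[(2R,3S)-3-methyl-3-(3-oxopropyl)oxiran-2-yl]-2-oxo-2,5-dihydrofuran-3-yl]methyl acetate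
Product: 18 [(5R)-4-[(1S,2Z)-1-hydroxy-3-iodobut-2-en-1-yl]-5-[(2R,3S)-3-methyl-3-(3-oxopropyl)oxiran-2-yl]-2-oxo-2,5-dihydrofuran-3-yl]methyl acetate
Conditions: N-iodosuccinimide, MeCN/ClCH2CN 4:1, 0 °C to rt
Reagents that add atoms: N-iodosuccinimide, O=C1CCC(=O)N1I
Why: Iododesilylation (ipso substitution of the vinylsilane) should proceed with retention to the (Z)-vinyl iodide; no other nucleophilic alkene is left in the molecule.

Step 13
Reactants: 18 [(5R)-4-[(1S,2Z)-1-hydroxy-3-iodobut-2-en-1-yl]-5-[(2R,3S)-3-methyl-3-(3-oxopropyl)oxiran-2-yl]-2-oxo-2,5-dihydrofuran-3-yl]methyl acetate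
Product: 19 [(5R)-4-[(1S,2Z)-3-iodo-1-(triethylsilyloxy)but-2-en-1-yl]-5-[(2R,3S)-3-methyl-3-(3-oxopropyl)oxiran-2-yl]-2-oxo-2,5-dihydrofuran-3-yl]methyl acetate
Conditions: Et3SiCl, imidazole, CH2Cl2, 0 °C
Reagents that add atoms: chlorotriethylsilane, CC[Si](Cl)(CC)CC
Why: Silylation protects the C8 hydroxyl so that only the C1 carbinol is oxidised in step 15.

Step 14
Reactants: 19 [(5R)-4-[(1S,2Z)-3-iodo-1-(triethylsilyloxy)but-2-en-1-yl]-5-[(2R,3S)-3-methyl-3-(3-oxopropyl)oxiran-2-yl]-2-oxo-2,5-dihydrofuran-3-yl]methyl acetate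
Product: 20 (4S,5R,6R,8S,9Z)-13-acetoxy-4,5-epoxy-1-hydroxy-8-(triethylsilyloxy)germacra-7(11),9-dien-12,6-olide (both C1 epimers)
Conditions: CrCl2 (8 equiv), NiCl2 (0.1 equiv), degassed DMSO/THF 3:1, slow addition to 0.003 M, rt
Reagents that add atoms: none
Why: Zerovalent nickel (from NiCl2 and CrCl2) inserts into the C10–I bond, the vinyl group passes to trivalent chromium with retention of the (Z) geometry, and the vinylchromium adds to the C1 aldehyde (Nozaki–Hiyama–Kishi reaction, used here as a macrocyclisation of the kind known for nine- and ten-membered carbocycles). Ring A is closed in a 10-exo-trig mode; the butenolide, the cis-epoxide and the (Z)-alkene take rotors out of the seco chain and high dilution should suppress intermolecular coupling. The only new stereocentre, the C1 carbinol, is controlled by nothing and needs no control because step 15 turns it into the carbonyl. The step needs chemoselectivity for the vinyl iodide over lactone, acetate, epoxide and silyl ether, which the mild, non-basic organochromium reagent secures, and it needs the (Z) geometry to survive, since that keeps C8–O and C1 on one side for the hemiketal of step 16.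

Step 15
Reactants: 20 (4S,5R,6R,8S,9Z)-13-acetoxy-4,5-epoxy-1-hydroxy-8-(triethylsilyloxy)germacra-7(11),9-dien-12,6-olide
Product: 21 (4S,5R,6R,8S,9Z)-13-acetoxy-4,5-epoxy-1-oxo-8-(triethylsilyloxy)germacra-7(11),9-dien-12,6-olide
Conditions: Dess–Martin periodinane, pyridine, CH2Cl2, 0 °C
Reagents that add atoms: none
Why: Dess–Martin oxidation of the allylic alcohol; both C1 epimers should converge on one (Z)-enone.

Step 16
Reactants: 21 (4S,5R,6R,8S,9Z)-13-acetoxy-4,5-epoxy-1-oxo-8-(triethylsilyloxy)germacra-7(11),9-dien-12,6-olide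
Product: 23 (1S,4S,5R,6R,8S)-13-acetoxy-4,5-epoxy-1-hydroxy-1,8-epoxygermacra-7(11),9-dien-12,6-olide (bridged hemiketal with 11-oxabicyclo[6.2.1]undec-9-ene core), via hydroxy enone 22 (not isolated)
Conditions: Bu4NF, AcOH (1:1), THF, 0 °C
Reagents that add atoms: none
Why: Buffered desilylation frees the C8 hydroxyl, which the (Z)-alkene holds next to the C1 carbonyl, so hemiketalisation (5-exo-trig) should be spontaneous and C8 dictates the C1 configuration of the bridge.

Step 17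
Reactants: 23 (1S,4S,5R,6R,8S)-13-acetoxy-4,5-epoxy-1-hydroxy-1,8-epoxygermacra-7(11),9-dien-12,6-olide
Product: 24 (1S,4S,5R,6R,8S,10S)-13-acetoxy-4,5-epoxy-1-hydroxy-1,8-epoxygermacr-7(11)-en-12,6-olide
Conditions: H2 (1 atm), 5% Rh/Al2O3, EtOAc, rt
Reagents that add atoms: none
Why: Heterogeneous hydrogenation of the 2,5-dihydrofuran alkene from its exo face (the side of the oxygen bridge, away from the six-carbon bridge) should put H on C10 cis to C8–H and set C10 (S); the tetrasubstituted, electron-poor butenolide alkene should resist.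

Step 18
Reactants: 24 (1S,4S,5R,6R,8S,10S)-13-acetoxy-4,5-epoxy-1-hydroxy-1,8-epoxygermacr-7(11)-en-12,6-olide; 25 methacrylic acid
Product: 27 CNP0128625.1, (4S,5R,6R,8R,10S)-13-acetoxy-4,5-epoxy-8-(methacryloyloxy)-1-oxogermacr-7(11)-en-12,6-olide, via open hydroxy ketone 26 (not isolated)
Conditions: PPh3, DIAD, toluene, 0 °C to rt
Reagents that add atoms: none
Why: Mitsunobu esterification; the hemiketal equilibrates with the γ-hydroxy ketone, whose secondary C8 hydroxyl is activated as the alkoxyphosphonium and displaced by methacrylate with inversion (SN2) to the (8R) ester, while the tertiary hemiketal hydroxyl is too hindered to react.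

**Compound list**

1 | nerol, (2Z)-3,7-dimethylocta-2,6-dien-1-ol | CC(C)=CCC/C(C)=C\CO | starting material
2 | [(2R,3S)-3-methyl-3-(4-methylpent-3-en-1-yl)oxiran-2-yl]methanol | CC(C)=CCC[C@]1(C)O[C@@H]1CO | intermediate
3 | (2S,3S)-3-methyl-3-(4-methylpent-3-en-1-yl)oxirane-2-carbaldehyde | CC(C)=CCC[C@]1(C)O[C@@H]1C=O | intermediate
4 | pent-3-yn-2-one | CC#CC(C)=O | starting material
5 | (6R)-6-hydroxy-6-[(2R,3S)-3-methyl-3-(4-methylpent-3-en-1-yl)oxiran-2-yl]hex-2-yn-4-one | CC(C)=CCC[C@]1(C)O[C@@H]1[C@H](O)CC(=O)C#CC | intermediate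
6 | (6R)-6-[(2R,3S)-3-methyl-3-(4-methylpent-3-en-1-yl)oxiran-2-yl]-6-(triethylsilyloxy)hex-2-yn-4-one | CC(C)=CCC[C@]1(C)O[C@@H]1[C@H](O[Si](CC)(CC)CC)CC(=O)C#CC | intermediate
7 | ethyl 3-bromo-2-oxopropanoate | CCOC(=O)C(=O)CBr | starting material
8 | ethyl 3-acetoxy-2-oxopropanoate | CCOC(=O)C(=O)COC(C)=O | intermediate
9 | ethyl (4R)-2-(acetoxymethyl)-3-(but-2-ynoyl)-2-hydroxy-4-[(2R,3S)-3-methyl-3-(4-methylpent-3-en-1-yl)oxiran-2-yl]-4-(triethylsilyloxy)butanoate, diastereomers at C7 and C11 | CC(C)=CCC[C@]1(C)O[C@@H]1[C@H](O[Si](CC)(CC)CC)C(C(=O)C#CC)C(O)(COC(C)=O)C(=O)OCC | intermediate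
10 | desilylated hydroxy ester, ethyl (4R)-2-(acetoxymethyl)-3-(but-2-ynoyl)-2,4-dihydroxy-4-[(2R,3S)-3-methyl-3-(4-methylpent-3-en-1-yl)oxiran-2-yl]butanoate | CC(C)=CCC[C@]1(C)O[C@@H]1[C@H](O)C(C(=O)C#CC)C(O)(COC(C)=O)C(=O)OCC | intermediate
11 | [(5R)-4-(but-2-ynoyl)-3-hydroxy-5-[(2R,3S)-3-methyl-3-(4-methylpent-3-en-1-yl)oxiran-2-yl]-2-oxooxolan-3-yl]methyl acetate | CC(C)=CCC[C@]1(C)O[C@@H]1[C@@H]2OC(=O)C(O)(COC(C)=O)C2C(=O)C#CC | intermediate
12 | tertiary mesylate of 11 | CC(C)=CCC[C@]1(C)O[C@@H]1[C@@H]2OC(=O)C(OS(C)(=O)=O)(COC(C)=O)C2C(=O)C#CC | intermediate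
13 | [(5R)-4-(but-2-ynoyl)-5-[(2R,3S)-3-methyl-3-(4-methylpent-3-en-1-yl)oxiran-2-yl]-2-oxo-2,5-dihydrofuran-3-yl]methyl acetate | CC(C)=CCC[C@]1(C)O[C@@H]1[C@@H]2OC(=O)C(COC(C)=O)=C2C(=O)C#CC | intermediate
14 | [(5R)-4-[(1S)-1-hydroxybut-2-yn-1-yl]-5-[(2R,3S)-3-methyl-3-(4-methylpent-3-en-1-yl)oxiran-2-yl]-2-oxo-2,5-dihydrofuran-3-yl]methyl acetate | CC(C)=CCC[C@]1(C)O[C@@H]1[C@@H]2OC(=O)C(COC(C)=O)=C2[C@@H](O)C#CC | intermediate
15 | vicinal diol of 14 (3,4-dihydroxy-4-methylpentyl side chain, C1 epimers) | CC(C)(O)C(O)CC[C@]1(C)O[C@@H]1[C@@H]2OC(=O)C(COC(C)=O)=C2[C@@H](O)C#CC | intermediate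
16 | [(5R)-4-[(1S)-1-hydroxybut-2-yn-1-yl]-5-[(2R,3S)-3-methyl-3-(3-oxopropyl)oxiran-2-yl]-2-oxo-2,5-dihydrofuran-3-yl]methyl acetate | O=CCC[C@]1(C)O[C@@H]1[C@@H]2OC(=O)C(COC(C)=O)=C2[C@@H](O)C#CC | intermediate
17 | [(5R)-4-[(1S,2Z)-1-hydroxy-3-(triethylsilyl)but-2-en-1-yl]-5-[(2R,3S)-3-methyl-3-(3-oxopropyl)oxiran-2-yl]-2-oxo-2,5-dihydrofuran-3-yl]methyl acetate | O=CCC[C@]1(C)O[C@@H]1[C@@H]2OC(=O)C(COC(C)=O)=C2[C@@H](O)/C=C(/C)[Si](CC)(CC)CC | intermediate
18 | [(5R)-4-[(1S,2Z)-1-hydroxy-3-iodobut-2-en-1-yl]-5-[(2R,3S)-3-methyl-3-(3-oxopropyl)oxiran-2-yl]-2-oxo-2,5-dihydrofuran-3-yl]methyl acetate | O=CCC[C@]1(C)O[C@@H]1[C@@H]2OC(=O)C(COC(C)=O)=C2[C@@H](O)/C=C(/C)I | intermediate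
19 | [(5R)-4-[(1S,2Z)-3-iodo-1-(triethylsilyloxy)but-2-en-1-yl]-5-[(2R,3S)-3-methyl-3-(3-oxopropyl)oxiran-2-yl]-2-oxo-2,5-dihydrofuran-3-yl]methyl acetate | O=CCC[C@]1(C)O[C@@H]1[C@@H]2OC(=O)C(COC(C)=O)=C2[C@@H](O[Si](CC)(CC)CC)/C=C(/C)I | intermediate
20 | (4S,5R,6R,8S,9Z)-13-acetoxy-4,5-epoxy-1-hydroxy-8-(triethylsilyloxy)germacra-7(11),9-dien-12,6-olide, C1 epimers | CC[Si](CC)(CC)O[C@H]1/C=C(/C)C(O)CC[C@]2(C)O[C@@H]2[C@@H]2OC(=O)C(COC(C)=O)=C21 | intermediate
21 | (4S,5R,6R,8S,9Z)-13-acetoxy-4,5-epoxy-1-oxo-8-(triethylsilyloxy)germacra-7(11),9-dien-12,6-olide | CC[Si](CC)(CC)O[C@H]1/C=C(/C)C(=O)CC[C@]2(C)O[C@@H]2[C@@H]2OC(=O)C(COC(C)=O)=C21 | intermediate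
22 | (4S,5R,6R,8S,9Z)-13-acetoxy-4,5-epoxy-8-hydroxy-1-oxogermacra-7(11),9-dien-12,6-olide | O[C@H]1/C=C(/C)C(=O)CC[C@]2(C)O[C@@H]2[C@@H]2OC(=O)C(COC(C)=O)=C21 | intermediate
23 | (1S,4S,5R,6R,8S)-13-acetoxy-4,5-epoxy-1-hydroxy-1,8-epoxygermacra-7(11),9-dien-12,6-olide (bridged hemiketal) | O[C@@]12CC[C@]3(C)O[C@@H]3[C@@H]3OC(=O)C(COC(C)=O)=C3[C@@H](O1)C=C2C | intermediate
24 | (1S,4S,5R,6R,8S,10S)-13-acetoxy-4,5-epoxy-1-hydroxy-1,8-epoxygermacr-7(11)-en-12,6-olide (bridged hemiketal) | O[C@@]12CC[C@]3(C)O[C@@H]3[C@@H]3OC(=O)C(COC(C)=O)=C3[C@@H](O1)C[C@@H]2C | intermediate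
25 | methacrylic acid | C=C(C)C(=O)O | starting material
26 | (4S,5R,6R,8S,10S)-13-acetoxy-4,5-epoxy-8-hydroxy-1-oxogermacr-7(11)-en-12,6-olide (open tautomer of 24) | O[C@H]1C[C@H](C)C(=O)CC[C@]2(C)O[C@@H]2[C@@H]2OC(=O)C(COC(C)=O)=C21 | intermediate
27 | CNP0128625.1, (4S,5R,6R,8R,10S)-13-acetoxy-4,5-epoxy-8-(methacryloyloxy)-1-oxogermacr-7(11)-en-12,6-olide | C=C(C)C(=O)O[C@@H]1C[C@H](C)C(=O)CC[C@]2(C)O[C@@H]2[C@@H]2OC(=O)C(COC(C)=O)=C21 | target

**Step count.** Total: 18 steps. Longest linear sequence: 17 steps (steps 1–4 and 6–18, from nerol); step 5 is a one-step side branch.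

**Steps most likely to fail**

1. Step 14. Intermolecular coupling or simple reduction of the vinyl iodide may outrun closure of the strained ten-membered ring. The fallback closes the same bond by an intramolecular Stille acylation. It sets out from 19: Pinnick oxidation (NaClO2, NaH2PO4, 2-methylbut-2-ene) should give the seco acid F1. Iodine–tin exchange with (Me3Sn)2 and catalytic Pd(PPh3)4 should give the vinylstannane acid F2. 1-Chloro-N,N,2-trimethylprop-1-en-1-amine should convert it into the acid chloride F3. Slow addition of this to Pd2(dba)3/tri(2-furyl)phosphine in THF should give the enone directly, and the fallback comes back to the route at 21.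

2. Step 18. Activation of the hemiketal hydroxyl, or elimination instead of substitution at the hindered C8, may compete with the inversion. The fallback replaces the redox condensation by sulfonate displacement. It sets out from 24: MsCl/Et3N at −20 °C should trap the open tautomer as the secondary mesylate F4. Cesium methacrylate (from 25 and Cs2CO3) with 18-crown-6 in toluene should displace it with inversion, and the fallback comes back at 27.

3. Step 6. Proton transfer from the enolisable keto ester to the ketone enolate, or retro-aldol on work-up, may prevent C7–C11 bond formation. The fallback makes the same bond intramolecularly. It sets out from 5: 3-bromo-2-oxopropanoic acid and KOAc should give 3-acetoxy-2-oxopropanoic acid F5. Steglich esterification (DCC, DMAP) of the C6 hydroxyl of 5 should give the keto ester F6. iPr2NEt in CH2Cl2 should then close the lactone by aldol addition of C7 to the ester's ketone carbonyl, and the fallback comes back at 11, bypassing steps 4–7.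

**Further compounds**

F1 | step 14 | 3-[(2S,3R)-3-[(2R)-4-(acetoxymethyl)-3-[(1S,2Z)-3-iodo-1-(triethylsilyloxy)but-2-en-1-yl]-5-oxo-2,5-dihydrofuran-2-yl]-2-methyloxiran-2-yl]propanoic acid | OC(=O)CC[C@]1(C)O[C@@H]1[C@@H]2OC(=O)C(COC(C)=O)=C2[C@@H](O[Si](CC)(CC)CC)/C=C(/C)I
F2 | step 14 | (Z)-trimethylstannyl analogue of F1 | OC(=O)CC[C@]1(C)O[C@@H]1[C@@H]2OC(=O)C(COC(C)=O)=C2[C@@H](O[Si](CC)(CC)CC)/C=C(/C)[Sn](C)(C)C
F3 | step 14 | acid chloride of F2 | ClC(=O)CC[C@]1(C)O[C@@H]1[C@@H]2OC(=O)C(COC(C)=O)=C2[C@@H](O[Si](CC)(CC)CC)/C=C(/C)[Sn](C)(C)C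
F4 | step 18 | (4S,5R,6R,8S,10S)-13-acetoxy-4,5-epoxy-8-(methanesulfonyloxy)-1-oxogermacr-7(11)-en-12,6-olide | CS(=O)(=O)O[C@H]1C[C@H](C)C(=O)CC[C@]2(C)O[C@@H]2[C@@H]2OC(=O)C(COC(C)=O)=C21
F5 | step 6 | 3-acetoxy-2-oxopropanoic acid | CC(=O)OCC(=O)C(=O)O
F6 | step 6 | (1R)-1-[(2R,3S)-3-methyl-3-(4-methylpent-3-en-1-yl)oxiran-2-yl]-3-oxohex-4-yn-1-yl 3-acetoxy-2-oxopropanoate | CC(C)=CCC[C@]1(C)O[C@@H]1[C@H](OC(=O)C(=O)COC(C)=O)CC(=O)C#CC
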